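Read two peaks against each other.

    starting material → target (k1 = 3.62 × 10⁻⁴ s⁻¹, Ea1 = 82.0 kJ mol⁻¹)
    starting material ⇌ intermediate A (K2 = 0.390, k2 = 5.46 × 10⁻⁵ s⁻¹, Ea2 = 85.0 kJ mol⁻¹, ΔH2 = −5.00 kJ mol⁻¹)
    starting material → intermediate B (k3 = 6.28 × 10⁻⁵ s⁻¹, Ea3 = 96.0 kJ mol⁻¹)
    intermediate B ⇌ intermediate C (K4 = 6.0, k4 = 3.26 × 10⁻⁴ s⁻¹, Ea4 = 98.0 kJ mol⁻¹, ΔH4 = −44.0 kJ mol⁻¹)
    intermediate A ⇌ intermediate D (K5 = 0.64, k5 = 3.15 × 10⁻⁵ s⁻¹, Ea5 = 103 kJ mol⁻¹, ΔH5 = 13.0 kJ mol⁻¹)
    2 starting material → homo dimer (k6 = 3.03 × 10⁻⁶ M⁻¹ s⁻¹, Ea6 = 83.0 kJ mol⁻¹)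
    target ⇌ isomer of the product (K7 = 0.848, k7 = 1.99 × 10⁻⁵ s⁻¹, Ea7 = 92.0 kJ mol⁻¹, ΔH7 = −52.0 kJ mol⁻¹)
    target → over-reaction product (k8 = 1.68 × 10⁻⁵ s⁻¹, Ea8 = 107 kJ mol⁻¹)
    (constants at 25 °C)

| flask | starting material | temperature | time | remark |
|---|---|---|---|---|
| teal | 0.050 M | −5 °C | 8.0 h |  |
| blue | 0.050 M | 25 °C | 8.0 h |  |
| grey | 0.050 M |  | 8.0 h | at −35 °C until 2.5 h, from then on at 25 °C |
| green | 0.050 M | −35 °C | 8.0 h |  |

- a species is counted by the starting material in it: one homo dimer counts as two
- a step written with two of one species runs at k times the square of its concentration and takes two of it each time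
- the list of constants is for 25 °C, to be carried to other temperatures by the activation energies and enthalpies

- which flask leads in amount of target, in percent of the starting material charged ("all alike" within 1.5 percentage points) (teal / blue / grey / green / all alike)
- how much target is there at the end, in percent of the starting material charged: teal
- how much target is there at the end, in percent of the starting material charged: blue
- how much target is there at the end, in percent of the starting material charged: grey
- how much target is there at the end, in percent of the starting material charged: green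

Starting material feeds target, and target leaves to the isomer and to the over-reaction product. Let m be the rate constant of the passing of starting material into target, and e the sum of the constants that take target to the isomer and to the over-reaction product. With S and P as the amounts of starting material and target, target gains mS and loses eP, if for now you count no return from the isomer. It therefore stops rising when P/S reaches this value at 25 °C:

X = m/e = 3.62 × 10⁻⁴ s⁻¹ / 3.67 × 10⁻⁵ s⁻¹ = 9.86

Call X the crossing ratio: on this count, below it the target peak grows, above it the peak shrinks.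

Now the clock on S. Intermediate A goes back at 1.40 × 10⁻⁴ s⁻¹, faster than it goes on to intermediate D at 3.15 × 10⁻⁵ s⁻¹, so I count it as a waiting room and not a leak. The homo dimer step starts at 3.03 × 10⁻⁷ s⁻¹ per starting material, far below the step to intermediate B at 6.28 × 10⁻⁵ s⁻¹. That leaves the target step and the step to intermediate B:

a = 4.25 × 10⁻⁴ s⁻¹, about ten times e

With these two rates the crossing comes at

ln(a/e)/(a − e) = 1.75 h

Blue stays warm for 8.0 h and grey for 5.50 h, both longer than that. On this reckoning blue and grey therefore spend their last hours on the falling side. In grey's cold hold m is 8.70 × 10⁻⁸ s⁻¹, which makes 0.0783 % of target by 2.5 h. So I count grey as blue with a shorter warm stage. The two-rate curve gives blue 32.4 % and grey 45.1 %.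

The weak link is the one-way isomer. Its constant of return is 2.35 × 10⁻⁵ s⁻¹, larger than the constant 1.99 × 10⁻⁵ s⁻¹ that forms it. Reforged, target and isomer form a pair with sum of rates 6.02 × 10⁻⁵ s⁻¹ and two decay rates:

fast 5.27 × 10⁻⁵ s⁻¹, slow 7.48 × 10⁻⁶ s⁻¹, fast share 0.646

Feeding this pair with the share m/a, delayed by 1/a, gives blue 38.4 % and grey 48.4 %.

Teal is another matter. At −5 °C, m is 8.94 × 10⁻⁶ s⁻¹ and e is 4.47 × 10⁻⁷ s⁻¹, so X becomes 20.0. If S stayed at its start, teal would make 25.8 % of target in 8.0 h, a P/S far under teal's X, so I expect teal's target still to be rising at the end. Green, at the m of grey's cold hold, makes 0.250 % on the same count. My reckoning puts grey first.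

The forecast says grey leads, with teal 22 %, blue 38.6 %, grey 47.9 % and green 0.25 %. Of blue it says “isomerisation and over-reaction erode it”. Mine is lower on blue, and higher on grey and teal.

The flasks give grey first: teal 21.9 %, blue 38.6 %, grey 47.8 %, green 0.250 %. Grey's target moves by 5 points with an end at 6.90 h or 9.26 h, all amounts held. At 8.00 h grey held 47.8 % of target beside 0.452 % of starting material, a ratio of 106, above the X of 25 °C, 9.86. Teal's ratio at 8.00 h was 0.301, and at 80.0 h it was 13.0, still under teal's X of 20.0.

The constants are assumed.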